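The time of reading, 15 h, may matter less than it seems: what is asked is a share of two products fed by one reagent, and dividing one rate by the other removes [reagent] and, while the two substrates stand equal, time and the charge as well.

| flask | left-handed substrate | right-handed substrate | gas | temperature | remark | time |
|---|---|---|---|---|---|---|
| noon | 0.80 M | 0.80 M | 20 mM (held) | 18 °C | run made earlier |  |
| dusk | 1.3 M | 1.3 M | 20 mM (held) | 45 °C | run made earlier |  |
| red | 0.57 M | 0.57 M | 20 mM (held) | 25 °C |  | 15 h |
| amber | 0.57 M | 0.57 M | 20 mM (held) | 40 °C |  | 15 h |
| blue | 0.57 M | 0.57 M | 20 mM (held) | 55 °C |  | 15 h |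
| ochre | 0.57 M | 0.57 M | 20 mM (held) | 45 °C |  | 15 h |
| violet | 0.57 M | 0.57 M | 20 mM (held) | 5 °C |  | 15 h |
| grey | 0.57 M | 0.57 M | 20 mM (held) | 10 °C |  | 15 h |

| run | time / h | left-handed product / % | right-handed product / % |
|---|---|---|---|
| noon | 1.33 | 1.0 | 0.8 |
| noon | 2.00 | 2.7 | 0.7 |
| noon | 3.00 | 3.4 | 1.3 |
| noon | 4.00 | 5.0 | 1.1 |
| noon | 6.00 | 7.7 | 2.7 |
| noon | 10.0 | 12.1 | 4.0 |
| noon | 15.0 | 17.9 | 6.2 |
| dusk | 0.333 | 0 | 0 |
| dusk | 1.00 | 0.9 | 0.8 |
| dusk | 1.33 | 2.0 | 1.4 |
| dusk | 2.00 | 2.4 | 1.2 |
| dusk | 4.00 | 4.7 | 3.8 |
| dusk | 6.00 | 7.1 | 5.3 |

(readings scatter by 0.3 percentage points)

* the flasks put in order of share of left-handed product in all that became left-handed product or right-handed product, best first, at 15 h (red / amber / blue / ochre / violet / grey)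
* the share of left-handed product in all that became left-handed product or right-handed product of the flask you put first, at 15 h
* the share of left-handed product in all that became left-handed product or right-handed product of the flask you put last, at 15 h

- reagent is single-handed; left-handed substrate and right-handed substrate are mirror images of each other, charged as a racemate, each of them at the stated concentration
- at the start none of reagent is dissolved
- steps under discussion: left-handed substrate <-> right-handed substrate; reagent + left-handed substrate -> left-handed product; reagent + right-handed substrate -> right-handed product; gas <-> reagent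
- the handed part of reagent does not stay in what it makes, so the products of the two hands are mirror images too

Each product forms from reagent and its own substrate, so at equal [left-handed substrate] and [right-handed substrate] the rate of left-handed product over that of right-handed product is a plain hand ratio s, the selectivity factor, and the share is s over one plus s. The last readings give 2.89 at noon and 1.34 at dusk, so a straight line of ln s against inverse temperature says that the activation energy of the right-handed step exceeds that of the left-handed step by 21.9 kJ mol⁻¹, the energy gap. My own reckoning carries this gap to s = 1.04 at 55 °C, a share of 51.0 %, and to s = 4.41 at 5 °C, a share of 81.5 %, with the flasks ranked by falling temperature.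

The objection is that equal substrates were assumed. If the substrates never interconverted, the same readings would give 3.35 at noon and 1.37 at dusk, and the gap would become 25.5 kJ mol⁻¹. The ratio at 55 °C would then be 1.02, close to the first estimate, while the ratio at 5 °C would rise to 5.48, a starting share of 84.6 %. Both ratios at 55 °C rest on the same noon and dusk readings, so their closeness speaks to the assumption of equal substrates and not to the line itself, which keeps the scatter of those readings; the low estimate remains a two-point extrapolation, and the top estimate is a range between these two shares.

The forecast gives violet > grey > red > amber > ochre > blue, with 81 % on top and 51 % at the bottom, and it warns that “depletion of the favoured hand may erode the share further”.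

The flasks give violet > grey > red > amber > ochre > blue, with 83.7 % in violet and 44.7 % in blue, which is 6.3 percentage points below the forecast.

    left-handed substrate ⇌ right-handed substrate (k = 0.530 h⁻¹, Ea = 88.0 kJ mol⁻¹)
    reagent + left-handed substrate → left-handed product (k = 4.00 M⁻¹ h⁻¹, Ea = 51.0 kJ mol⁻¹)
    reagent + right-handed substrate → right-handed product (k = 1.70 M⁻¹ h⁻¹, Ea = 80.0 kJ mol⁻¹)
    gas ⇌ reagent, rate k4*(csat - [reagent]) (kL = 3.00 h⁻¹)
    (constants at 25 °C)

In blue at 7.23 h, the half-life of right-handed substrate by its step is 8.9 h, shorter than the 11 h of left-handed substrate by its own step, and their ratio of 0.809 is the hand ratio of blue. That ratio stands below the 1.04 of the line, and it matches the 0.808 that the share of blue implies. Carried by the energy gap from this ratio to a flask like blue kept at 80 °C, s becomes 0.458, a share of 31.4 %, and that flask stands at 27.6 %.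

Readings and results come from a simulation for substances that don't exist; noise was put on by code.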